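In a one-step world, free monomer lost reappears in chains. Yet the summer flask at 8.00 h reads 25.8% in chains and 2.8% free, with 71.4% gone where we cannot read it.

| setting | summer | noon | flask |
|---|---|---|---|
| free monomer | 0.39 M | 0.39 M | 0.39 M |
| initiator | 4.7 mol% | 7.1 mol% | 4.7 mol% |
| remark | the very flask that is asked about, followed so far | run made earlier |  |
| time |  |  | 40 h |

| run | time / h | monomer in chains / % | free monomer / % |
|---|---|---|---|
| summer | 1.00 | 11.1 | 31.7 |
| summer | 2.50 | 17.9 | 12.6 |
| summer | 3.00 | 20.2 | 10.1 |
| summer | 5.00 | 22.7 | 6.1 |
| summer | 6.00 | 24.1 | 2.7 |
| summer | 8.00 | 25.8 | 2.8 |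
| noon | 2.00 | 24.3 | 15.6 |
| noon | 6.00 | 32.1 | 2.3 |
| noon | 12.0 | 30.5 | 2.8 |
| noon | 15.0 | 32.4 | 1.1 |
| noon | 25.0 | 32.8 | 0 |
| noon | 30.0 | 33.8 | 0 |
| noon | 40.0 | 32.2 | 1.5 |

(readings scatter by 1 percentage point)

- a reading or a percentage of monomer in chains counts all its forms, free or not
- the reaction counts as stopped when no species that holds the free monomer changes by six tenths of a point or more over the second half of the time

1. the state of affairs at 40 h: stopped, and by what, or still going (no working catalyst is left / it is still moving / forward and back rates have come level / all of the free monomer has reacted)
2. monomer in chains at 40 h, in percent of the free monomer charged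

For whoever takes the bench: we carry the split (a selectivity factor), monomer in chains per unit of monomer gone the unseen way, a mean over the run so far, 0.361 in summer. Noon at 40.0 h reads 0.486. At that mean split, summer ends at 26.5%. But the mean errs, since between 5.00 h and 8.00 h summer gained 3.1 percentage points in chains while free monomer fell 3.3 points, and if the remainder goes wholly into chains, summer reaches 28.6%. So at 40 h expect a value between these, with free monomer gone, as noon's read 0% at 25.0 h. Keep the loading as charged if this estimate is to stand, since noon, with more initiator, reads a larger split, as loading to the power 0.717.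

The forecast differs on the ending: no working catalyst is left, with 27.5% (25.5% to 31%): “So I expect summer to stop through catalyst loss near 27–28.”

    initiator + monomer in chains ⇌ idle complex, settled at all times (K = 50.0 M⁻¹)
    2 free monomer → self-condensation product (k = 2.20 M⁻¹ h⁻¹)
    free monomer + living end → monomer in chains + living end, rate k3*[living end]*[free monomer] (k = 15.4 M⁻¹ h⁻¹)
    free monomer + initiator → living end + monomer in chains (k = 10.6 M⁻¹ h⁻¹)

The flask gives all of the free monomer has reacted, with 27.7% in chains, so the forecast's number holds and its ending does not: at 40.0 h free monomer stands at 0%, while 2.2% of the initiator and 0.0157 M of living end remain. Against 72.3% of self-condensation product, the split is 0.383. The neighbour flask takes 19 mol% of initiator, and the same power gives a split of 0.983, hence 49.6% in chains. That neighbour ends with free monomer at 0% and 50.5% in chains.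

The earlier runs and the new flask come from a simulation on assumed constants; scatter was added.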